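**Retrosynthetic overview**

1. Target 39 is an 18-membered oxazole macrolactone. The last C–C bond made is the ring bond between the carbinol carbon (the one next to the lactone O–CH) and the neighbouring methoxy-bearing carbon, by an SmI2 Barbier macrocyclisation of aldehyde / α-methoxy 2-pyridyl sulfone 36 that closes the ring and sets both stereocentres.
2. Enabling feature: in the ring's CH(OMe)–CH(OH) pair the methoxy carbon sits at the aldehyde oxidation level next to a CH2, so it is carried as a dimethyl acetal from citronellal and then made nucleophilic through the sulfone. The carbinol carbon sits next to the acyloxy-bearing allylic ring carbon, whose stereocentre steers the addition (Felkin–Anh).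
3. Seco ester 34 comes from Yamaguchi esterification of fragment 1 (acid 17: (S)-citronellal, oxazole from serine, HWE, crotylboration, cross-metathesis) with fragment 2 (alcohol 32: D-glyceraldehyde acetonide, Wittig, copper-mediated coupling with alkyne 23 from (R)-lactic acid, semi-hydrogenation).
4. Ring order: oxazole ring first (step 3), 18-membered lactone ring last (step 28); one fluoride step then frees the two hydroxyls and the acid.

Key step: step 28

Remark: compounds 16, 17 and 33–37 are mixtures of epimers at the sulfur-bearing methoxy carbon (drawn without configuration); that centre is erased and reset in step 28.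

**Fragment 1 (acid 17)**

Step 1
Reactants: 1 (S)-citronellal
Product: 2 (S)-citronellal dimethyl acetal
Conditions: HC(OMe)3, MeOH, PPTS (cat.), rt
Reagents that add atoms: trimethyl orthoformate COC(OC)OC
Why: Mild acetalisation should protect the aldehyde carbon (the later methoxy carbon) for the next ten steps, PPTS being too weak to start the carbonyl-ene cyclisation of citronellal.

Step 2
Reactants: 2 (S)-citronellal dimethyl acetal
Product: 4 (4S)-6,6-dimethoxy-4-methylhexanal, via ozonide 3 (not isolated)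
Conditions: O3, CH2Cl2, −78 °C; then PPh3, −78 °C to rt
Reagents that add atoms: ozone [O-][O+]=O
Why: Ozonolysis with reductive work-up should cleave the only alkene to the aldehyde without touching the acetal or the methyl stereocentre.

Step 3
Reactants: 4 (4S)-6,6-dimethoxy-4-methylhexanal
Product: 7 methyl 2-[(3S)-5,5-dimethoxy-3-methylpentyl]oxazole-4-carboxylate, via oxazolidine 5 (not isolated), via oxazoline 6 (not isolated)
Conditions: L-Ser-OMe·HCl, Et3N, MgSO4, CH2Cl2, rt; then BrCCl3, DBU, 0 °C to rt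
Reagents that add atoms: L-serine methyl ester hydrochloride COC(=O)[C@@H](N)CO.Cl
Why: Condensation to the oxazolidine followed by two bromination–dehydrobromination cycles (oxidative aromatisation) should give the 2,4-disubstituted oxazole, the serine stereocentre being destroyed on purpose.

Step 4
Reactants: 7 oxazole methyl ester
Product: 8 Weinreb amide (N-methoxy-N-methyl oxazole-4-carboxamide)
Conditions: MeNH(OMe)·HCl, i-PrMgCl, THF, −20 °C
Reagents that add atoms: N,O-dimethylhydroxylamine hydrochloride CNOC.Cl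
Why: Aminolysis of the ester by the magnesium amide (Weinreb amide formation) should be clean at low temperature.

Step 5
Reactants: 8 Weinreb amide
Product: 9 4-acetyloxazole (methyl ketone)
Conditions: MeMgBr, THF, 0 °C
Reagents that add atoms: methylmagnesium bromide C[Mg]Br
Why: Weinreb ketone synthesis; the chelated tetrahedral adduct prevents over-addition.

Step 6
Reactants: 9 methyl ketone
Product: 10 ethyl (E)-3-(oxazol-4-yl)but-2-enoate
Conditions: (EtO)2P(O)CH2CO2Et, NaH, THF, 0 to 60 °C
Reagents that add atoms: triethyl phosphonoacetate CCOC(=O)CP(=O)(OCC)OCC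
Why: Horner–Wadsworth–Emmons olefination of the heteroaryl methyl ketone should favour the E-enoate (oxazole trans to the ester), the minor Z-isomer being removed by chromatography.

Step 7
Reactants: 10 (E)-enoate
Product: 11 (E)-allylic alcohol
Conditions: DIBAL-H (i-Bu2AlH), CH2Cl2, −78 °C; Rochelle salt
Reagents that add atoms: none
Why: 1,2-Reduction of the enoate by DIBAL-H leaves the acetal and the alkene geometry intact.

Step 8
Reactants: 11 (E)-allylic alcohol
Product: 12 (E)-3-(oxazol-4-yl)but-2-enal
Conditions: MnO2, CH2Cl2, rt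
Reagents that add atoms: none
Why: Chemoselective allylic oxidation with MnO2 gives the enal without isomerising the alkene.

Step 9
Reactants: 12 (E)-enal
Product: 13 (2E,4R,5S)-5-methyl-2-(oxazol-4-yl)hepta-2,6-dien-4-ol (syn homoallylic alcohol)
Conditions: (Z)-crotyl-B(pin), (R)-TRIP (5 mol %), toluene, −30 °C; aqueous work-up
Reagents that add atoms: (Z)-crotylboronic acid pinacol ester C/C=C\CB1OC(C)(C)C(C)(C)O1
Why: Chiral phosphoric acid-catalysed crotylboration through a closed chair transition state; the Z-crotyl geometry should give the syn methyl/hydroxyl pair and the (R)-catalyst the (R)-carbinol.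

Step 10
Reactants: 13 syn homoallylic alcohol
Product: 14 TBS ether of 13
Conditions: TBSCl, imidazole, DMF, rt
Reagents that add atoms: tert-butyldimethylsilyl chloride CC(C)(C)[Si](C)(C)Cl
Why: Standard silylation; imidazole conditions avoid the silyl triflate that would activate the dimethyl acetal.

Step 11
Reactants: 14 TBS ether
Product: 15 (2E)-enoic acid (5-silyloxy-4-methyl-6-oxazolylhepta-2,6-dienoic acid, acetal intact)
Conditions: acrylic acid, second-generation Grubbs catalyst (5 mol %), CH2Cl2, 40 °C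
Reagents that add atoms: acrylic acid C=CC(=O)O
Why: Cross-metathesis of the terminal alkene with acrylic acid should give the E-enoic acid, the trisubstituted alkene being inert.

Step 12
Reactants: 15 acetal acid
Product: 16 mixed O,S-acetal (methoxy 2-pyridylthio acetal)
Conditions: 2-mercaptopyridine, BF3·OEt2, CH2Cl2, −40 °C
Reagents that add atoms: 2-mercaptopyridine Sc1ccccn1
Why: Lewis acid-mediated exchange of one methoxy group through the oxocarbenium ion (monothioacetal formation) keeps the second methoxy group, which is the methoxy group of the target.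

Step 13
Reactants: 16 mixed O,S-acetal
Product: 17 α-methoxy 2-pyridyl sulfone acid (fragment 1)
Conditions: H2O2 (30 %), (NH4)6Mo7O24·4H2O (cat.), EtOH, 0 °C to rt
Reagents that add atoms: hydrogen peroxide OO
Why: Molybdate-catalysed sulfide-to-sulfone oxidation should be much faster than epoxidation of the oxazole-conjugated trisubstituted alkene or the electron-poor enoic acid.

**Alkyne 23**

Step 14
Reactants: 18 (R)-lactic acid
Product: 19 (2R,5R)-2-tert-butyl-5-methyl-1,3-dioxolan-4-one (cis)
Conditions: t-BuCHO, TsOH (cat.), pentane, reflux (Dean–Stark); crystallisation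
Reagents that add atoms: pivalaldehyde CC(C)(C)C=O
Why: Acetalisation to the Seebach dioxolanone; the cis isomer is the thermodynamic product and stores the lactate chirality at the acetal carbon.

Step 15
Reactants: 19 cis-dioxolanone
Product: 21 (2R,5S)-2-tert-butyl-5-methyl-5-(prop-2-ynyl)-1,3-dioxolan-4-one, via lithium enolate 20 (not isolated)
Conditions: LDA, THF, −78 °C; propargyl bromide, −78 to −30 °C
Reagents that add atoms: propargyl bromide C#CCBr
Why: Seebach self-regeneration of stereocentres; the enolate should be alkylated anti to the tert-butyl group, which sets the tertiary carbinol centre.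

Step 16
Reactants: 21 propargyl dioxolanone
Product: 22 2-(trimethylsilyl)ethyl (S)-2-hydroxy-2-methylpent-4-ynoate
Conditions: Me3SiCH2CH2OH, NaH (cat.), THF, 0 °C to rt
Reagents that add atoms: 2-(trimethylsilyl)ethanol C[Si](C)(C)CCO
Why: Alkoxide-catalysed transesterification opens the dioxolanone and releases pivalaldehyde without touching the quaternary centre.

Step 17
Reactants: 22 tertiary hydroxy ester
Product: 23 triethylsilyl ether of 22 (alkyne piece)
Conditions: TESOTf, 2,6-lutidine, CH2Cl2, −78 to 0 °C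
Reagents that add atoms: triethylsilyl triflate CC[Si](CC)(CC)OS(=O)(=O)C(F)(F)F
Why: Silyl triflate silylation masks the tertiary hydroxyl, which would otherwise protonate the organosamarium in step 28.

**Fragment 2 (alcohol 32)**

Step 18
Reactants: 24 2,3-O-isopropylidene-D-glyceraldehyde
Product: 25 ethyl (S,E)-3-(2,2-dimethyl-1,3-dioxolan-4-yl)-2-methylacrylate
Conditions: Ph3P=C(Me)CO2Et, CH2Cl2, rt
Reagents that add atoms: ethyl 2-(triphenylphosphoranylidene)propanoate CCOC(=O)C(C)=P(c1ccccc1)(c1ccccc1)c1ccccc1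
Why: Wittig reaction with the stabilised ylide should give the E-trisubstituted enoate; the chiral-pool centre (the later lactone O–CH) is not touched.

Step 19
Reactants: 25 acetonide enoate
Product: 26 ethyl (S,E)-4,5-dihydroxy-2-methylpent-2-enoate
Conditions: AcOH/H2O 4:1, 40 °C
Reagents that add atoms: none
Why: Acid hydrolysis of the terminal acetonide; the E-alkene prevents lactonisation.

Step 20
Reactants: 26 diol ester
Product: 28 primary PMB ether (secondary hydroxyl free), via stannylene acetal 27 (not isolated)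
Conditions: Bu2SnO, toluene, reflux; then PMBCl, Bu4NI (cat.), 80 °C
Reagents that add atoms: 4-methoxybenzyl chloride COc1ccc(CCl)cc1
Why: Stannylene acetal-mediated alkylation is selective for the primary oxygen of a 1,2-diol.

Step 21
Reactants: 28 PMB ether enoate
Product: 29 (E)-allylic diol
Conditions: DIBAL-H (i-Bu2AlH), CH2Cl2, −78 °C; Rochelle salt
Reagents that add atoms: none
Why: DIBAL-H 1,2-reduction of the enoate to the primary allylic alcohol.

Step 22
Reactants: 29 allylic diol
Product: 30 primary allylic bromide (secondary hydroxyl free)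
Conditions: CBr4 (1.05 equiv), PPh3, CH2Cl2, −30 °C
Reagents that add atoms: carbon tetrabromide BrC(Br)(Br)Br
Why: Appel bromination is kinetically selective for the primary allylic hydroxyl at low temperature with one equivalent of reagent.

Step 23
Reactants: 30 allylic bromide; 23 terminal alkyne
Product: 31 skipped enyne
Conditions: CuI, NaI, Cs2CO3, DMF, rt
Reagents that add atoms: none
Why: Copper-mediated coupling of a terminal alkyne with a primary allylic bromide proceeds by direct (SN2) substitution and keeps the E-alkene.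

Step 24
Reactants: 31 skipped enyne
Product: 32 (E,Z)-skipped diene alcohol (fragment 2)
Conditions: H2 (1 atm), Pd/CaCO3 poisoned with Pb(OAc)2, quinoline, EtOAc, rt
Reagents that add atoms: none
Why: Lindlar semi-hydrogenation delivers the Z-alkene by syn addition and leaves the trisubstituted alkene and the PMB ether untouched.

**Union and end game**

Step 25
Reactants: 17 fragment 1 acid; 32 fragment 2 alcohol
Product: 34 seco ester, via mixed anhydride 33 (not isolated)
Conditions: 2,4,6-Cl3C6H2COCl, Et3N, THF, rt; then 32, DMAP, toluene, rt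
Reagents that add atoms: none
Why: Yamaguchi esterification acylates the only free (secondary allylic) hydroxyl with retention; the hindered tertiary silyl ether and the sulfone are spectators.

Step 26
Reactants: 34 seco ester
Product: 35 primary alcohol
Conditions: DDQ, CH2Cl2/pH 7 buffer, 0 °C; no chromatography
Reagents that add atoms: none
Why: Oxidative PMB cleavage under buffered conditions; the 2-acyloxy-1-ol is taken on at once to outrun 1,2-acyl migration.

Step 27
Reactants: 35 primary alcohol
Product: 36 α-acyloxy aldehyde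
Conditions: Dess–Martin periodinane, NaHCO3, CH2Cl2, 0 °C; used crude
Reagents that add atoms: none
Why: Dess–Martin oxidation under buffered, non-basic conditions should give the aldehyde without epimerising the allylic α-centre or moving the β,γ-alkene into conjugation.

Step 28
Reactants: 36 α-acyloxy aldehyde / α-methoxy 2-pyridyl sulfone
Product: 38 protected macrolactone, via organosamarium 37 (not isolated)
Conditions: SmI2 (2.2 equiv, added over 1 h), THF, 1 mM, 0 °C to rt; sat. NH4Cl, 0 °C
Reagents that add atoms: none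
Why: Proposed new method: two single-electron transfers from SmI2 cleave the C–S bond of the 2-pyridyl sulfone to the α-methoxyalkyl radical and then to the α-methoxyalkyl organosamarium 37 (trivalent samarium), which adds to the tethered aldehyde faster than divalent samarium reduces an aliphatic aldehyde in THF without HMPA; the closest known reaction is the SmI2 Barbier coupling of glycosyl 2-pyridyl sulfones with aldehydes (C-glycoside synthesis), run here intramolecularly as in SmI2 Barbier and Reformatsky macrocyclisations. The 18-membered lactone ring closes by nucleophilic addition to the exocyclic C=O (18-exo-trig) at high dilution, helped by the rigid oxazole, E-alkene and s-trans ester units of the seco chain. The carbinol centre should be controlled by the adjacent acyloxy-bearing stereocentre: Felkin–Anh addition anti to the non-chelating acyloxy group gives the 1,2-anti relation. The methoxy centre is set in the same step because the organosamarium is configurationally labile: samarium bridging the methoxy oxygen and the aldehyde oxygen holds the two oxygens gauche and the two chain arms anti, which should give the 1,2-syn methoxy alcohol. The step needs reduction of the sulfone before the aldehyde, the enoate or the allylic ester (secured by the easily reduced pyridyl sulfone and the absence of HMPA) and no acyl shift of the samarium alkoxide onto the neighbouring ester (cold buffered quench).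

Step 29
Reactants: 38 protected macrolactone
Product: 39 target (CNP0112511.2)
Conditions: TBAF, AcOH (1:1), THF, 0 °C to rt
Reagents that add atoms: none
Why: Fluoride-induced global desilylation removes the TBS and TES ethers and fragments the 2-(trimethylsilyl)ethyl ester (β-elimination to ethylene); acetic acid buffering should suppress translactonisation onto the free neighbouring hydroxyl.

**Compound list**

1 | (S)-citronellal | O=CC[C@@H](C)CCC=C(C)C | starting material
2 | (S)-citronellal dimethyl acetal | COC(OC)C[C@@H](C)CCC=C(C)C | intermediate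
3 | ozonide of 2 (1,2,4-trioxolane) | COC(OC)C[C@@H](C)CCC1OOC(C)(C)O1 | intermediate
4 | (4S)-6,6-dimethoxy-4-methylhexanal | COC(OC)C[C@@H](C)CCC=O | intermediate
5 | oxazolidine from 4 and L-serine methyl ester (epimers at C2) | COC(OC)C[C@@H](C)CCC1N[C@@H](CO1)C(=O)OC | intermediate
6 | oxazoline (4,5-dihydrooxazole-4-carboxylate) | COC(OC)C[C@@H](C)CCC1=N[C@@H](CO1)C(=O)OC | intermediate
7 | methyl 2-[(3S)-5,5-dimethoxy-3-methylpentyl]oxazole-4-carboxylate | COC(OC)C[C@@H](C)CCc1nc(co1)C(=O)OC | intermediate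
8 | Weinreb amide of 7 | COC(OC)C[C@@H](C)CCc1nc(co1)C(=O)N(C)OC | intermediate
9 | 4-acetyl-2-[(3S)-5,5-dimethoxy-3-methylpentyl]oxazole | COC(OC)C[C@@H](C)CCc1nc(co1)C(C)=O | intermediate
10 | ethyl (E)-3-(oxazol-4-yl)but-2-enoate derivative | COC(OC)C[C@@H](C)CCc1nc(co1)/C(C)=C/C(=O)OCC | intermediate
11 | (E)-3-(oxazol-4-yl)but-2-en-1-ol derivative | COC(OC)C[C@@H](C)CCc1nc(co1)/C(C)=C/CO | intermediate
12 | (E)-3-(oxazol-4-yl)but-2-enal derivative | COC(OC)C[C@@H](C)CCc1nc(co1)/C(C)=C/C=O | intermediate
13 | (2E,4R,5S)-5-methyl-2-(oxazol-4-yl)hepta-2,6-dien-4-ol derivative (syn) | COC(OC)C[C@@H](C)CCc1nc(co1)/C(C)=C/[C@H](O)[C@@H](C)C=C | intermediate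
14 | TBS ether of 13 | COC(OC)C[C@@H](C)CCc1nc(co1)/C(C)=C/[C@H](O[Si](C)(C)C(C)(C)C)[C@@H](C)C=C | intermediate
15 | (2E,6E)-5-(TBS-oxy)-4-methyl-6-(oxazol-4-yl)hepta-2,6-dienoic acid, 4,5-syn, acetal intact | COC(OC)C[C@@H](C)CCc1nc(co1)/C(C)=C/[C@H](O[Si](C)(C)C(C)(C)C)[C@@H](C)/C=C/C(=O)O | intermediate
16 | methoxy 2-pyridylthio acetal of 15 (epimers) | COC(Sc1ccccn1)C[C@@H](C)CCc1nc(co1)/C(C)=C/[C@H](O[Si](C)(C)C(C)(C)C)[C@@H](C)/C=C/C(=O)O | intermediate
17 | fragment 1: α-methoxy 2-pyridyl sulfone acid (epimers) | COC(C[C@@H](C)CCc1nc(co1)/C(C)=C/[C@H](O[Si](C)(C)C(C)(C)C)[C@@H](C)/C=C/C(=O)O)S(=O)(=O)c1ccccn1 | intermediate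
18 | (R)-lactic acid | C[C@@H](O)C(=O)O | starting material
19 | (2R,5R)-2-tert-butyl-5-methyl-1,3-dioxolan-4-one | C[C@H]1O[C@@H](C(C)(C)C)OC1=O | intermediate
20 | lithium enolate of 19 | [Li+].[O-]C1=C(C)O[C@@H](C(C)(C)C)O1 | intermediate
21 | (2R,5S)-2-tert-butyl-5-methyl-5-(prop-2-ynyl)-1,3-dioxolan-4-one | C#CC[C@]1(C)O[C@@H](C(C)(C)C)OC1=O | intermediate
22 | 2-(trimethylsilyl)ethyl (S)-2-hydroxy-2-methylpent-4-ynoate | C#CC[C@](C)(O)C(=O)OCC[Si](C)(C)C | intermediate
23 | 2-(trimethylsilyl)ethyl (S)-2-methyl-2-(triethylsilyloxy)pent-4-ynoate | C#CC[C@](C)(O[Si](CC)(CC)CC)C(=O)OCC[Si](C)(C)C | intermediate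
24 | 2,3-O-isopropylidene-D-glyceraldehyde | O=C[C@H]1COC(C)(C)O1 | starting material
25 | ethyl (S,E)-3-(2,2-dimethyl-1,3-dioxolan-4-yl)-2-methylacrylate | CCOC(=O)/C(C)=C/[C@H]1COC(C)(C)O1 | intermediate
26 | ethyl (S,E)-4,5-dihydroxy-2-methylpent-2-enoate | CCOC(=O)/C(C)=C/[C@H](O)CO | intermediate
27 | dibutylstannylene acetal of 26 | CCOC(=O)/C(C)=C/[C@H]1CO[Sn](CCCC)(CCCC)O1 | intermediate
28 | ethyl (S,E)-4-hydroxy-5-(4-methoxybenzyloxy)-2-methylpent-2-enoate | CCOC(=O)/C(C)=C/[C@H](O)COCc1ccc(OC)cc1 | intermediate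
29 | (S,E)-5-(4-methoxybenzyloxy)-2-methylpent-2-ene-1,4-diol | OC/C(C)=C/[C@H](O)COCc1ccc(OC)cc1 | intermediate
30 | (S,E)-5-bromo-1-(4-methoxybenzyloxy)-4-methylpent-3-en-2-ol | BrC/C(C)=C/[C@H](O)COCc1ccc(OC)cc1 | intermediate
31 | skipped enyne from 30 and 23 | O[C@@H](/C=C(\C)CC#CC[C@](C)(O[Si](CC)(CC)CC)C(=O)OCC[Si](C)(C)C)COCc1ccc(OC)cc1 | intermediate
32 | fragment 2: (E,Z)-skipped diene alcohol | O[C@@H](/C=C(\C)C/C=C\C[C@](C)(O[Si](CC)(CC)CC)C(=O)OCC[Si](C)(C)C)COCc1ccc(OC)cc1 | intermediate
33 | 2,4,6-trichlorobenzoic mixed anhydride of 17 | COC(C[C@@H](C)CCc1nc(co1)/C(C)=C/[C@H](O[Si](C)(C)C(C)(C)C)[C@@H](C)/C=C/C(=O)OC(=O)c1c(Cl)cc(Cl)cc1Cl)S(=O)(=O)c1ccccn1 | intermediate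
34 | seco ester (PMB ether) | COC(C[C@@H](C)CCc1nc(co1)/C(C)=C/[C@H](O[Si](C)(C)C(C)(C)C)[C@@H](C)/C=C/C(=O)O[C@@H](/C=C(\C)C/C=C\C[C@](C)(O[Si](CC)(CC)CC)C(=O)OCC[Si](C)(C)C)COCc1ccc(OC)cc1)S(=O)(=O)c1ccccn1 | intermediate
35 | seco ester primary alcohol | COC(C[C@@H](C)CCc1nc(co1)/C(C)=C/[C@H](O[Si](C)(C)C(C)(C)C)[C@@H](C)/C=C/C(=O)O[C@@H](/C=C(\C)C/C=C\C[C@](C)(O[Si](CC)(CC)CC)C(=O)OCC[Si](C)(C)C)CO)S(=O)(=O)c1ccccn1 | intermediate
36 | seco α-acyloxy aldehyde | COC(C[C@@H](C)CCc1nc(co1)/C(C)=C/[C@H](O[Si](C)(C)C(C)(C)C)[C@@H](C)/C=C/C(=O)O[C@@H](/C=C(\C)C/C=C\C[C@](C)(O[Si](CC)(CC)CC)C(=O)OCC[Si](C)(C)C)C=O)S(=O)(=O)c1ccccn1 | intermediate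
37 | α-methoxyalkylsamarium diiodide from 36 | COC(C[C@@H](C)CCc1nc(co1)/C(C)=C/[C@H](O[Si](C)(C)C(C)(C)C)[C@@H](C)/C=C/C(=O)O[C@@H](/C=C(\C)C/C=C\C[C@](C)(O[Si](CC)(CC)CC)C(=O)OCC[Si](C)(C)C)C=O)[Sm](I)I | intermediate
38 | protected macrolactone (O-TBS, O-TES, TMSE ester; ring hydroxyl free) | CO[C@H]1C[C@@H](C)CCc2nc(co2)/C(C)=C/[C@H](O[Si](C)(C)C(C)(C)C)[C@@H](C)/C=C/C(=O)O[C@@H](/C=C(\C)C/C=C\C[C@](C)(O[Si](CC)(CC)CC)C(=O)OCC[Si](C)(C)C)[C@@H]1O | intermediate
39 | CNP0112511.2 | CO[C@H]1C[C@@H](C)CCc2nc(co2)/C(C)=C/[C@H](O)[C@@H](C)/C=C/C(=O)O[C@@H](/C=C(\C)C/C=C\C[C@](C)(O)C(=O)O)[C@@H]1O | target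

**Totals and risks**

Total steps: 29. Longest linear sequence: 18 (steps 1–13, then 25–29).

Steps most likely to fail:

1. Step 28. Poor facial selectivity at the methoxy carbon, or ketyl formation at the α-acyloxy aldehyde followed by loss of the acyloxy group, would erode the macrocyclisation. Fallback with known chemistry: make the same bond between two open fragments by the established intermolecular SmI2 Barbier coupling of a 2-pyridyl sulfone with an aldehyde, then close the ring by Yamaguchi macrolactonisation. It sets out from 17 and 32. Acid 17 is esterified (allyl alcohol, EDC, DMAP) to allyl ester F1. Alcohol 32 is silylated (TESCl, imidazole) to silyl ether F2, freed from PMB (DDQ) to primary alcohol F3 and oxidised (Dess–Martin) to the configurationally robust α-silyloxy aldehyde F4. SmI2 in THF unites F1 and F4 to the Felkin adduct F5, which TBSOTf/2,6-lutidine converts to bis-silyl ether F6. PPTS in MeOH removes only the secondary allylic TES group to give alcohol F7, and Pd(PPh3)4/morpholine cleaves the allyl ester to seco acid F8. Yamaguchi macrolactonisation gives macrolactone F9, the O-TBS ether of 38, which the conditions of step 29 convert to 39, where the route is rejoined.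

2. Step 26. Migration of the acyl group from the secondary oxygen to the freshly freed primary hydroxyl (and oxidation of the skipped diene by DDQ at this late stage) would scramble the seco ester. Fallback: remove the PMB group before the ester exists and never free the alcohol next to it. From 32, DDQ gives diol F10, TESCl/imidazole at −40 °C silylates the primary hydroxyl to give silyl ether F11, and Yamaguchi esterification with 17 gives seco ester F12. Swern conditions ((COCl)2, DMSO; i-Pr2NEt, −78 °C) oxidise the primary TES ether of F12 directly to aldehyde 36, where the route is rejoined.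

3. Step 13. Competing epoxidation of the trisubstituted alkene or N-oxidation during the peroxide oxidation would lower the yield. Fallback: make the sulfone without an oxidant by direct exchange of one methoxy group of acetal 15 with pyridine-2-sulfinic acid (sodium pyridine-2-sulfinate, BF3·OEt2, CH2Cl2, −20 °C), the way anomeric sulfones are made from acetals and sulfinic acids. It sets out from 15 and returns at 17 without new compounds.

**Further compounds**

F1 | step 28 | allyl ester of 17 | COC(C[C@@H](C)CCc1nc(co1)/C(C)=C/[C@H](O[Si](C)(C)C(C)(C)C)[C@@H](C)/C=C/C(=O)OCC=C)S(=O)(=O)c1ccccn1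
F2 | step 28 | secondary TES ether of 32 | CC[Si](CC)(CC)O[C@@H](/C=C(\C)C/C=C\C[C@](C)(O[Si](CC)(CC)CC)C(=O)OCC[Si](C)(C)C)COCc1ccc(OC)cc1
F3 | step 28 | primary alcohol from F2 | CC[Si](CC)(CC)O[C@@H](/C=C(\C)C/C=C\C[C@](C)(O[Si](CC)(CC)CC)C(=O)OCC[Si](C)(C)C)CO
F4 | step 28 | α-triethylsilyloxy aldehyde | CC[Si](CC)(CC)O[C@@H](/C=C(\C)C/C=C\C[C@](C)(O[Si](CC)(CC)CC)C(=O)OCC[Si](C)(C)C)C=O
F5 | step 28 | open-chain Barbier adduct (allyl ester, secondary TES ether, free carbinol) | CO[C@@H](C[C@@H](C)CCc1nc(co1)/C(C)=C/[C@H](O[Si](C)(C)C(C)(C)C)[C@@H](C)/C=C/C(=O)OCC=C)[C@@H](O)[C@@H](O[Si](CC)(CC)CC)/C=C(\C)C/C=C\C[C@](C)(O[Si](CC)(CC)CC)C(=O)OCC[Si](C)(C)C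
F6 | step 28 | O-TBS ether of F5 | CO[C@@H](C[C@@H](C)CCc1nc(co1)/C(C)=C/[C@H](O[Si](C)(C)C(C)(C)C)[C@@H](C)/C=C/C(=O)OCC=C)[C@@H](O[Si](C)(C)C(C)(C)C)[C@@H](O[Si](CC)(CC)CC)/C=C(\C)C/C=C\C[C@](C)(O[Si](CC)(CC)CC)C(=O)OCC[Si](C)(C)C
F7 | step 28 | allylic alcohol from F6 (secondary TES removed) | CO[C@@H](C[C@@H](C)CCc1nc(co1)/C(C)=C/[C@H](O[Si](C)(C)C(C)(C)C)[C@@H](C)/C=C/C(=O)OCC=C)[C@@H](O[Si](C)(C)C(C)(C)C)[C@@H](O)/C=C(\C)C/C=C\C[C@](C)(O[Si](CC)(CC)CC)C(=O)OCC[Si](C)(C)C
F8 | step 28 | seco hydroxy acid | CO[C@@H](C[C@@H](C)CCc1nc(co1)/C(C)=C/[C@H](O[Si](C)(C)C(C)(C)C)[C@@H](C)/C=C/C(=O)O)[C@@H](O[Si](C)(C)C(C)(C)C)[C@@H](O)/C=C(\C)C/C=C\C[C@](C)(O[Si](CC)(CC)CC)C(=O)OCC[Si](C)(C)C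
F9 | step 28 | O-TBS ether of macrolactone 38 | CO[C@H]1C[C@@H](C)CCc2nc(co2)/C(C)=C/[C@H](O[Si](C)(C)C(C)(C)C)[C@@H](C)/C=C/C(=O)O[C@@H](/C=C(\C)C/C=C\C[C@](C)(O[Si](CC)(CC)CC)C(=O)OCC[Si](C)(C)C)[C@@H]1O[Si](C)(C)C(C)(C)C
F10 | step 26 | diol from 32 | O[C@@H](/C=C(\C)C/C=C\C[C@](C)(O[Si](CC)(CC)CC)C(=O)OCC[Si](C)(C)C)CO
F11 | step 26 | primary TES ether of F10 | O[C@@H](/C=C(\C)C/C=C\C[C@](C)(O[Si](CC)(CC)CC)C(=O)OCC[Si](C)(C)C)CO[Si](CC)(CC)CC
F12 | step 26 | seco ester with primary TES ether | COC(C[C@@H](C)CCc1nc(co1)/C(C)=C/[C@H](O[Si](C)(C)C(C)(C)C)[C@@H](C)/C=C/C(=O)O[C@@H](/C=C(\C)C/C=C\C[C@](C)(O[Si](CC)(CC)CC)C(=O)OCC[Si](C)(C)C)CO[Si](CC)(CC)CC)S(=O)(=O)c1ccccn1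
F0 | step 13 | none | none
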